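The plan rests on cutting ring A at C4a–C5 and C8–C8a. Around that ring the ketone-bearing C4a, the O1-bearing C8a, the alkylated C8 and the oxygenated C7 sit in a row, which is exactly the pattern left when a 1-methoxy-3-silyloxy-1,3-diene with a substituent on its nucleophilic end adds to the C5=C6 double bond of a (2S)-2-aryl-5-(p-tolylsulfinyl)-2,3-dihydropyran-4-one. In one thermal operation both bonds form, ring A closes, and expulsion of p-toluenesulfenic acid and methanol makes it aromatic; C2, installed earlier by a catalytic asymmetric hetero-Diels–Alder reaction, is not touched. The diene brings the whole Z side chain, and every hydroxyl travels as a TBS ether so that one buffered fluoride step finishes the synthesis.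

Key step: step 11

Remarks on the chemistry
- Numbering: flavanone numbering (O1, C2, C3, C4, C4a, C5–C8, C8a) for 18–21; pyranone numbering (O1, C2 aryl, C3, C4 carbonyl, C5, C6) for 5–7; chain numbering C1–C8 for 16 and 17.
- Assumption: sulfoxide 7 is used as the mixture of both configurations at sulfur, because sulfur leaves in step 11.
- Assumption: the facial sense of the catalyst in step 2 is assigned by analogy with the behaviour of BINOL–titanium catalysts toward aromatic aldehydes; it is to be verified on the first batch and the ligand antipode used if the sense is reversed.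
- Any material that loses the C7 silyl group in step 11 is the same flavanone one silyl group short and can be carried into step 12 together with 20.
- The catechol is silylated and not protected as acetals, so that no acid is needed at the end, when the free C7 phenol sits next to the allylic side chain.

Step 1
Reactants: 1 3,4-dihydroxybenzaldehyde
Product: 2 3,4-bis[(tert-butyldimethylsilyl)oxy]benzaldehyde
Conditions: TBSCl, imidazole, DMF, 0 °C → rt
Reagents that add atoms: tert-butyldimethylsilyl chloride, CC(C)(C)[Si](C)(C)Cl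
Why: Imidazole-promoted O-silylation of both phenols, to which the aldehyde is inert; no stereocentre is involved.

Step 2
Reactants: 2 3,4-bis[(tert-butyldimethylsilyl)oxy]benzaldehyde; 3 Danishefsky's diene, (E)-1-methoxy-3-(trimethylsilyloxy)buta-1,3-diene
Product: 5 (2S)-2-{3,4-bis[(tert-butyldimethylsilyl)oxy]phenyl}-2,3-dihydro-4H-pyran-4-one, via Mukaiyama aldol adduct 4 (not isolated)
Conditions: Ti(OiPr)4 (10 mol %), (S)-BINOL (20 mol %), 4 Å MS, Et2O, −20 °C; then CF3CO2H, CH2Cl2, 0 °C
Reagents that add atoms: none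
Why: Catalytic asymmetric hetero-Diels–Alder reaction in its Mukaiyama aldol/cyclisation form, in which the chiral BINOL–titanium complex binds the aldehyde and should direct the nucleophilic diene terminus to the Si face, setting C2 as S, after which brief CF3CO2H treatment closes the ring with loss of methanol and leaves the aryl silyl ethers intact.

Step 3
Reactants: 5 (2S)-2-{3,4-bis[(tert-butyldimethylsilyl)oxy]phenyl}-2,3-dihydro-4H-pyran-4-one
Product: 6 (2S)-2-{3,4-bis[(tert-butyldimethylsilyl)oxy]phenyl}-5-(p-tolylsulfanyl)-2,3-dihydro-4H-pyran-4-one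
Conditions: p-TolSCl [fresh, from (p-TolS)2 and SO2Cl2], CH2Cl2, −78 °C; then pyridine, −78 → 0 °C
Reagents that add atoms: p-toluenesulfenyl chloride, Cc1ccc(SCl)cc1
Why: Electrophilic α-sulfenylation of a vinylogous ester by addition–elimination, in which the sulfenyl chloride attacks the nucleophilic C5, the C6 oxocarbenium ion loses the C5 proton to pyridine, and a base this weak should not open the pyranone, so C2 is preserved.

Step 4
Reactants: 6 (2S)-2-{3,4-bis[(tert-butyldimethylsilyl)oxy]phenyl}-5-(p-tolylsulfanyl)-2,3-dihydro-4H-pyran-4-one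
Product: 7 (2S)-2-{3,4-bis[(tert-butyldimethylsilyl)oxy]phenyl}-5-(p-tolylsulfinyl)-2,3-dihydro-4H-pyran-4-one (both configurations at sulfur)
Conditions: mCPBA (1.0 equiv), CH2Cl2, −78 → −40 °C
Reagents that add atoms: 3-chloroperbenzoic acid, O=C(OO)c1cccc(Cl)c1
Why: Chemoselective peracid oxidation of sulfide to sulfoxide, sulfur being far more nucleophilic than the push–pull C5=C6 bond; the new sulfur stereocentre is left uncontrolled because it is lost in step 11.

Step 5
Reactants: 8 propargyl alcohol (prop-2-yn-1-ol)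
Product: 10 (2Z)-3-iodo-2-methylprop-2-en-1-ol, via vinylmagnesium alkoxide 9 (not isolated)
Conditions: MeMgBr (3 equiv), CuI (10 mol %), THF, −20 °C → rt; then I2, −20 °C; aq NH4Cl
Reagents that add atoms: methylmagnesium bromide, C[Mg]Br; iodine, II
Why: Copper-catalysed, alkoxide-directed anti-carbomagnesiation of the propargylic alcohol places methyl on C2 and magnesium on C3 cis to the CH2O group within a five-membered chelate, and iodinolysis with retention fixes the Z geometry.

Step 6
Reactants: 10 (2Z)-3-iodo-2-methylprop-2-en-1-ol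
Product: 11 tert-butyl{[(2Z)-3-iodo-2-methylprop-2-en-1-yl]oxy}dimethylsilane
Conditions: TBSCl, imidazole, CH2Cl2, 0 °C → rt
Reagents that add atoms: tert-butyldimethylsilyl chloride, CC(C)(C)[Si](C)(C)Cl
Why: Standard O-silylation of a primary allylic alcohol that does not touch the vinyl iodide or its geometry.

Step 7
Reactants: 11 tert-butyl{[(2Z)-3-iodo-2-methylprop-2-en-1-yl]oxy}dimethylsilane
Product: 12 (2Z)-4-[(tert-butyldimethylsilyl)oxy]-3-methylbut-2-en-1-ol
Conditions: Bu3SnCH2OH, Pd(PPh3)4 (5 mol %), dioxane, 90 °C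
Reagents that add atoms: (tributylstannyl)methanol, OC[Sn](CCCC)(CCCC)CCCC
Why: Stille hydroxymethylation, in which oxidative addition and reductive elimination at the sp2 carbon proceed with retention so the Z geometry is kept, the oxygenated CH2OH group transfers from tin in preference to butyl, and no vinyllithium is formed that could undergo 1,4 O-to-C silyl migration.

Step 8
Reactants: 12 (2Z)-4-[(tert-butyldimethylsilyl)oxy]-3-methylbut-2-en-1-ol
Product: 13 {[(2Z)-4-bromo-2-methylbut-2-en-1-yl]oxy}(tert-butyl)dimethylsilane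
Conditions: CBr4, PPh3, CH2Cl2, −20 → 0 °C
Reagents that add atoms: carbon tetrabromide, BrC(Br)(Br)Br
Why: Appel reaction, an SN2 displacement of the oxyphosphonium group by bromide at the primary allylic carbon, which at low temperature should leave the trisubstituted Z double bond and the silyl ether untouched.

Step 9
Reactants: 14 (3E)-4-methoxybut-3-en-2-one (2 equiv); 13 {[(2Z)-4-bromo-2-methylbut-2-en-1-yl]oxy}(tert-butyl)dimethylsilane
Product: 16 (1E,6Z)-8-[(tert-butyldimethylsilyl)oxy]-1-methoxy-7-methylocta-1,6-dien-3-one, via lithium enolate 15 (not isolated)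
Conditions: LDA, THF, −78 °C; then 13, DMPU, −78 → −30 °C
Reagents that add atoms: none
Why: Stork–Danheiser-type kinetic deprotonation of the vinylogous ester at its only enolisable position gives the cross-conjugated lithium enolate, which is alkylated by SN2 at the primary allylic bromide with retention of the Z olefin, the excess of enolate limiting dialkylation.

Step 10
Reactants: 16 (1E,6Z)-8-[(tert-butyldimethylsilyl)oxy]-1-methoxy-7-methylocta-1,6-dien-3-one
Product: 17 (1E,3Z,6Z)-3,8-bis[(tert-butyldimethylsilyl)oxy]-1-methoxy-7-methylocta-1,3,6-triene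
Conditions: TBSOTf, Et3N, Et2O, 0 °C → rt
Reagents that add atoms: tert-butyldimethylsilyl triflate, CC(C)(C)[Si](C)(C)OS(=O)(=O)C(F)(F)F
Why: Soft enolisation and O-silylation toward the only α-CH2 gives the silyl dienol ether, and the thermodynamically preferred 3Z isomer is expected, in which the chain is trans to the vinyl group and therefore points outward in the s-cis diene.

Step 11
Reactants: 7 (2S)-2-{3,4-bis[(tert-butyldimethylsilyl)oxy]phenyl}-5-(p-tolylsulfinyl)-2,3-dihydro-4H-pyran-4-one; 17 (1E,3Z,6Z)-3,8-bis[(tert-butyldimethylsilyl)oxy]-1-methoxy-7-methylocta-1,3,6-triene (2 equiv)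
Product: 20 (2S)-7-[(tert-butyldimethylsilyl)oxy]-2-{3,4-bis[(tert-butyldimethylsilyl)oxy]phenyl}-8-{(2Z)-4-[(tert-butyldimethylsilyl)oxy]-3-methylbut-2-en-1-yl}-2,3-dihydro-4H-chromen-4-one, via Diels–Alder adduct 18 (not isolated), via methoxy dihydroflavanone 19 (not isolated)
Conditions: 4 Å MS, PhMe, 100 °C; then SiO2, CH2Cl2, rt
Reagents that add atoms: none
Why: Normal-electron-demand Diels–Alder reaction followed by two eliminations: the chain-bearing diene terminus C4 bonds to the electrophilic β-carbon C6 of the doubly activated enone (the future C8a) and the methoxy-bearing terminus C1 bonds to the sulfinyl-bearing α-carbon C5 (the future C4a), giving the cis-fused adduct 18. The closest known reaction type is the Diels–Alder/aromatisation of 3-sulfinylchromones, sulfinylquinones and α-sulfinyl enones with Danishefsky-type dienes, from which this dienophile differs only in having an alkyl instead of an aryl enol-ether oxygen. Ring A is closed by this suprafacial [4+2] cycloaddition, both σ-bonds (C4a–C5 and C8–C8a) arising in one pericyclic event rather than through an exo or endo cyclisation. Because the addition is suprafacial the sulfinyl group and H-8a are cis, so thermal syn-elimination (Ei) of p-toluenesulfenic acid restores the C4a=C8a bond to give 19, whose C5 methoxy group and C8 hydrogen then leave by 1,4-elimination (completed on silica if needed) to give the arene; every new sp3 centre and the sulfur centre are erased, so no stereocentre is created and C2, none of whose bonds is touched, stays S. The selectivity needed is regiochemical and follows from matched polarisation (ketone and sulfoxide both on C5 make C6 the acceptor terminus, the 1-methoxy and 3-silyloxy groups make C4 the donor terminus), while the 3Z geometry keeps the chain outward in the reacting s-cis diene. Anhydrous, neutral conditions should keep the silyl enol ether intact until the sulfoxide has left, so that C8a becomes sp2 before a C7 ketone could expel O1.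

Step 12
Reactants: 20 (2S)-7-[(tert-butyldimethylsilyl)oxy]-2-{3,4-bis[(tert-butyldimethylsilyl)oxy]phenyl}-8-{(2Z)-4-[(tert-butyldimethylsilyl)oxy]-3-methylbut-2-en-1-yl}-2,3-dihydro-4H-chromen-4-one
Product: 21 (2S)-2-(3,4-dihydroxyphenyl)-7-hydroxy-8-[(2Z)-4-hydroxy-3-methylbut-2-en-1-yl]-2,3-dihydro-4H-chromen-4-one
Conditions: TBAF, AcOH (1:1, excess), THF, 0 °C → rt
Reagents that add atoms: none
Why: Fluoride-mediated desilylation of the three aryl and one primary alkyl silyl ethers, with acetic acid buffering the phenoxides so that neither retro-oxa-Michael opening of ring C (which would racemise C2) nor acid-promoted cyclisation of the C7 phenol onto the side chain should occur, and with the Z olefin unaffected.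

Compound list
1 | 3,4-dihydroxybenzaldehyde | O=Cc1ccc(O)c(O)c1 | starting material
2 | 3,4-bis[(tert-butyldimethylsilyl)oxy]benzaldehyde | O=Cc1ccc(O[Si](C)(C)C(C)(C)C)c(O[Si](C)(C)C(C)(C)C)c1 | intermediate
3 | Danishefsky's diene, (E)-1-methoxy-3-(trimethylsilyloxy)buta-1,3-diene | CO/C=C/C(=C)O[Si](C)(C)C | starting material
4 | (1E,5S)-5-{3,4-bis[(tert-butyldimethylsilyl)oxy]phenyl}-1-methoxy-5-(trimethylsilyloxy)pent-1-en-3-one | CO/C=C/C(=O)C[C@H](O[Si](C)(C)C)c1ccc(O[Si](C)(C)C(C)(C)C)c(O[Si](C)(C)C(C)(C)C)c1 | intermediate (not isolated)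
5 | (2S)-2-{3,4-bis[(tert-butyldimethylsilyl)oxy]phenyl}-2,3-dihydro-4H-pyran-4-one | O=C1C=CO[C@H](c2ccc(O[Si](C)(C)C(C)(C)C)c(O[Si](C)(C)C(C)(C)C)c2)C1 | intermediate
6 | (2S)-2-{3,4-bis[(tert-butyldimethylsilyl)oxy]phenyl}-5-(p-tolylsulfanyl)-2,3-dihydro-4H-pyran-4-one | Cc1ccc(SC2=CO[C@H](c3ccc(O[Si](C)(C)C(C)(C)C)c(O[Si](C)(C)C(C)(C)C)c3)CC2=O)cc1 | intermediate
7 | (2S)-2-{3,4-bis[(tert-butyldimethylsilyl)oxy]phenyl}-5-(p-tolylsulfinyl)-2,3-dihydro-4H-pyran-4-one, both configurations at sulfur | Cc1ccc(S(=O)C2=CO[C@H](c3ccc(O[Si](C)(C)C(C)(C)C)c(O[Si](C)(C)C(C)(C)C)c3)CC2=O)cc1 | intermediate (key-step precursor, dienophile)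
8 | propargyl alcohol (prop-2-yn-1-ol) | C#CCO | starting material
9 | bromomagnesium (2Z)-3-(bromomagnesio)-2-methylprop-2-en-1-olate | C/C(=C/[Mg]Br)CO[Mg]Br | intermediate (not isolated)
10 | (2Z)-3-iodo-2-methylprop-2-en-1-ol | C/C(=C/I)CO | intermediate
11 | tert-butyl{[(2Z)-3-iodo-2-methylprop-2-en-1-yl]oxy}dimethylsilane | C/C(=C/I)CO[Si](C)(C)C(C)(C)C | intermediate
12 | (2Z)-4-[(tert-butyldimethylsilyl)oxy]-3-methylbut-2-en-1-ol | C/C(=C/CO)CO[Si](C)(C)C(C)(C)C | intermediate
13 | {[(2Z)-4-bromo-2-methylbut-2-en-1-yl]oxy}(tert-butyl)dimethylsilane | C/C(=C/CBr)CO[Si](C)(C)C(C)(C)C | intermediate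
14 | (3E)-4-methoxybut-3-en-2-one | CO/C=C/C(C)=O | starting material
15 | lithium (3E)-4-methoxybuta-1,3-dien-2-olate | CO/C=C/C(=C)O[Li] | intermediate (not isolated)
16 | (1E,6Z)-8-[(tert-butyldimethylsilyl)oxy]-1-methoxy-7-methylocta-1,6-dien-3-one | CO/C=C/C(=O)CC/C=C(/C)CO[Si](C)(C)C(C)(C)C | intermediate
17 | (1E,3Z,6Z)-3,8-bis[(tert-butyldimethylsilyl)oxy]-1-methoxy-7-methylocta-1,3,6-triene | CO/C=C/C(O[Si](C)(C)C(C)(C)C)=C/C/C=C(/C)CO[Si](C)(C)C(C)(C)C | intermediate (key-step precursor, diene)
18 | cis-fused Diels–Alder adduct, (2S)-5-methoxy-4a-(p-tolylsulfinyl)-7-(TBS-oxy)-4a,5,8,8a-tetrahydroflavanone carrying the protected side chain at C8 and the bis-TBS catechol at C2; transient centres C4a, C5, C8, C8a and sulfur not assigned, all are erased | COC1C=C(O[Si](C)(C)C(C)(C)C)C(C/C=C(/C)CO[Si](C)(C)C(C)(C)C)C2O[C@H](c3ccc(O[Si](C)(C)C(C)(C)C)c(O[Si](C)(C)C(C)(C)C)c3)CC(=O)C12S(=O)c1ccc(C)cc1 | intermediate (not isolated)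
19 | (2S)-5-methoxy-7-(TBS-oxy)-5,8-dihydroflavanone carrying the same C8 and C2 substituents; transient centres C5 and C8 not assigned | COC1C=C(O[Si](C)(C)C(C)(C)C)C(C/C=C(/C)CO[Si](C)(C)C(C)(C)C)C2=C1C(=O)C[C@@H](c1ccc(O[Si](C)(C)C(C)(C)C)c(O[Si](C)(C)C(C)(C)C)c1)O2 | intermediate (not isolated)
20 | (2S)-7-[(tert-butyldimethylsilyl)oxy]-2-{3,4-bis[(tert-butyldimethylsilyl)oxy]phenyl}-8-{(2Z)-4-[(tert-butyldimethylsilyl)oxy]-3-methylbut-2-en-1-yl}-2,3-dihydro-4H-chromen-4-one | C/C(=C/Cc1c(O[Si](C)(C)C(C)(C)C)ccc2c1O[C@H](c1ccc(O[Si](C)(C)C(C)(C)C)c(O[Si](C)(C)C(C)(C)C)c1)CC2=O)CO[Si](C)(C)C(C)(C)C | intermediate (key-step product)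
21 | (2S)-2-(3,4-dihydroxyphenyl)-7-hydroxy-8-[(2Z)-4-hydroxy-3-methylbut-2-en-1-yl]-2,3-dihydro-4H-chromen-4-one | C/C(=C/Cc1c(O)ccc2c1O[C@H](c1ccc(O)c(O)c1)CC2=O)CO | target

Total step count: 12
Longest linear sequence: 8 steps (8 → 21, steps 5–12); the dienophile arm is 4 steps (1 → 7) before the convergent step 11.

Steps most likely to fail

Step 11. The cycloaddition may stall because a fully substituted centre (C4a) and a tertiary centre (C8) are formed side by side on a dienophile that is deactivated by its enol-ether oxygen. The sulfoxide may also eliminate toward C5 instead of C8a, or the silyl enol ether may hydrolyse early, which would let O1 be expelled from C8a and open ring C. The fallback buys ring A as an arene and sets C2 by conjugate arylation. It sets out from bromide 13: nuclear C-alkylation of commercial 2,4-dihydroxyacetophenone at its doubly activated C3 position (KOH, aqueous MeOH, 0 °C) should give 1-{2,4-dihydroxy-3-[(2Z)-4-(TBS-oxy)-3-methylbut-2-en-1-yl]phenyl}ethanone F1. Silylation of the non-chelated 4-hydroxyl (TBSCl, imidazole) gives the 4-O-TBS ketone F2, and heating with DMF dimethyl acetal gives the enaminone F3. Mild acid (SiO2 or AcOH) closes F3 with loss of dimethylamine to the 7-TBS-oxy-8-alkylchromone F4. In parallel, commercial 4-bromocatechol is silylated to 4-bromo-1,2-bis(TBS-oxy)benzene F5 and converted (n-BuLi, B(OiPr)3, then aqueous NH4Cl) into [3,4-bis(TBS-oxy)phenyl]boronic acid F6. Asymmetric conjugate addition of F6 to F4 with Pd(OCOCF3)2 (divalent palladium) and a tert-butyl pyridine-oxazoline ligand, antipode chosen to give 2S, comes back to the route at 20.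

Step 3. The sulfenyl chloride may also attack the electron-rich catechol ring or react twice, and chloride-adduct formation without clean elimination, or base-induced opening of the pyranone, would erode yield or the C2 configuration. The fallback separates C–H functionalisation from C–S bond formation. It sets out from 5: iodination with I2/pyridine in CH2Cl2, the standard α-halogenation of this ring system, gives (2S)-2-[3,4-bis(TBS-oxy)phenyl]-5-iodo-2,3-dihydro-4H-pyran-4-one F7. Palladium-catalysed C–S cross-coupling of F7 with p-thiocresol (Pd2(dba)3, zerovalent palladium, Xantphos, i-Pr2NEt, dioxane, 60 °C) comes back to the route at 6.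

Step 9. Proton exchange between enolate 15 and product 16 may lead to dialkylation, the vinylogous-ester enolate may react sluggishly, and SN2′ attack would scramble the side chain. The fallback uses a more nucleophilic dianion and installs the enol ether afterwards. It sets out from 13: γ-alkylation of the dianion of formylacetone (commercial sodium salt of 4-hydroxybut-3-en-2-one, LDA, THF, −78 → 0 °C) gives (6Z)-8-(TBS-oxy)-7-methyl-3-oxooct-6-enal F8, obtained as its enol. O-Methylation at the formyl oxygen (Me2SO4, K2CO3, acetone) comes back to the route at 16.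

Further compounds
F1 | step 11 | 1-{2,4-dihydroxy-3-[(2Z)-4-[(tert-butyldimethylsilyl)oxy]-3-methylbut-2-en-1-yl]phenyl}ethanone | CC(=O)c1ccc(O)c(C/C=C(/C)CO[Si](C)(C)C(C)(C)C)c1O
F2 | step 11 | 1-{4-[(tert-butyldimethylsilyl)oxy]-2-hydroxy-3-[(2Z)-4-[(tert-butyldimethylsilyl)oxy]-3-methylbut-2-en-1-yl]phenyl}ethanone | CC(=O)c1ccc(O[Si](C)(C)C(C)(C)C)c(C/C=C(/C)CO[Si](C)(C)C(C)(C)C)c1O
F3 | step 11 | (2E)-3-(dimethylamino)-1-{4-[(tert-butyldimethylsilyl)oxy]-2-hydroxy-3-[(2Z)-4-[(tert-butyldimethylsilyl)oxy]-3-methylbut-2-en-1-yl]phenyl}prop-2-en-1-one | CN(C)/C=C/C(=O)c1ccc(O[Si](C)(C)C(C)(C)C)c(C/C=C(/C)CO[Si](C)(C)C(C)(C)C)c1O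
F4 | step 11 | 7-[(tert-butyldimethylsilyl)oxy]-8-[(2Z)-4-[(tert-butyldimethylsilyl)oxy]-3-methylbut-2-en-1-yl]-4H-chromen-4-one | O=c1ccoc2c(C/C=C(/C)CO[Si](C)(C)C(C)(C)C)c(O[Si](C)(C)C(C)(C)C)ccc12
F5 | step 11 | 4-bromo-1,2-bis[(tert-butyldimethylsilyl)oxy]benzene | Brc1ccc(O[Si](C)(C)C(C)(C)C)c(O[Si](C)(C)C(C)(C)C)c1
F6 | step 11 | {3,4-bis[(tert-butyldimethylsilyl)oxy]phenyl}boronic acid | OB(O)c1ccc(O[Si](C)(C)C(C)(C)C)c(O[Si](C)(C)C(C)(C)C)c1
F7 | step 3 | (2S)-2-{3,4-bis[(tert-butyldimethylsilyl)oxy]phenyl}-5-iodo-2,3-dihydro-4H-pyran-4-one | O=C1C(I)=CO[C@H](c2ccc(O[Si](C)(C)C(C)(C)C)c(O[Si](C)(C)C(C)(C)C)c2)C1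
F8 | step 9 | (6Z)-8-[(tert-butyldimethylsilyl)oxy]-7-methyl-3-oxooct-6-enal | O=CCC(=O)CC/C=C(/C)CO[Si](C)(C)C(C)(C)C
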